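The earlier runs and the new flask are calculated from invented constants.

- The leftover free electrophile at 30.0 h is the reading to reckon from: 61% of the charge in the cedar run at 1.4 equiv, and 44% in the maple run at 2.6 equiv.

| flask | electrophile | nucleophile | remark | time |
|---|---|---|---|---|
| cedar | 0.10 M | 1.4 equiv | run made earlier |  |
| maple | 0.10 M | 2.6 equiv | run made earlier |  |
| Tuesday's | 0.10 M | 2.00 equiv |  | 30 h |
| Saturday's | 0.10 M | 4.00 equiv |  | 30 h |

| run | time / h | electrophile / % | target / % |
|---|---|---|---|
| cedar | 8.00 | 86 | 11 |
| cedar | 15.0 | 73 | 14 |
| cedar | 25.0 | 64 | 18 |
| cedar | 30.0 | 61 | 24 |
| maple | 4.00 | 82 | 12 |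
| maple | 10.0 | 65 | 17 |
| maple | 20.0 | 53 | 18 |
| maple | 30.0 | 44 | 19 |

(readings scatter by 2 percentage points)

- what was read earlier has a scatter of 2 percentage points, one standard deviation
- a reading or a percentage of target counts all its forms, free or not
- what has gone from electrophile into another species counts as reacted, even if it can come back
- a reading of electrophile is of its free form alone

- part of the electrophile that has reacted at the end, Tuesday's
- part of the electrophile that has reacted at the end, Saturday's
- what raising the equivalents of nucleophile from its lowest to its highest value here does to the part of the electrophile that has reacted (changes below 5 percentage points count as none) (it falls / it rises / no change)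

- For a plain bimolecular step with nucleophile in excess (pseudo-first-order), at fixed time and electrophile charge, the negative logarithm of the free fraction grows in step with the equivalents, so a constant ratio is the zero of the scale.
- That ratio reads 0.353 in the cedar run and 0.316 in the maple run, a gap that a scatter of 2 percentage points does not clearly separate, with mean 0.334.
- This mean is the exponent per equivalent, the negative logarithm of the free fraction at 30 h divided by the equivalents of nucleophile.
- First rung: target in the maple run reads 17% at 10.0 h and 19% at 30.0 h, a rise of 2 points against a scatter of 2 points, while the share that is neither free electrophile nor target climbs from 18.0% to 37.0%.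
- Next rung: the exponent gives free electrophile a half-life of 15.5 h at Saturday's charge, about half of that flask's 30 h.
- Slowest rung: the half-life at Tuesday's charge is 31.1 h, close to the run's length.
- The reacted part, one minus the free fraction, is therefore reckoned here at 48.8% for Tuesday's and 73.8% for Saturday's.
- The forecast says 48% (43% to 52%) and 69% (60% to 78%), and it rises, “with the 4 equiv figure being an extrapolation and so less certain”; at Saturday's it stands lower than the reckoning here.
- The simulation gives 48.4% for Tuesday's and 70.2% for Saturday's, and it rises by 22 points, inside both forecast ranges.

    electrophile + nucleophile → acid set free + target (k = 0.140 M⁻¹ h⁻¹)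
    nucleophile + acid set free ⇌ protonated nucleophile, settled at all times (K = 240 M⁻¹)
    electrophile + target ⇌ idle adduct, settled at all times (K = 6.90 M⁻¹)
    nucleophile + target → over-reaction product (k = 0.400 M⁻¹ h⁻¹)

- Put back on the exponent scale, Tuesday's result gives 0.331 and Saturday's 0.302, lower than the carried 0.334. A neighbour of Saturday's charged with 10.0 equiv is reckoned with the carried exponent at 3.54% free electrophile at 30.0 h. That flask holds 4.25% free electrophile, with 95.7% reacted.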